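**Plan**

- Cuts: the C1–OH bond of ring A is traced back to C1–B and then to C1–Si. Ring A itself is then opened at C1–C6 and C2–C3 (retro-[4+2], with SO2 restored as a one-atom bridge). Last, the O–CH2 bond between the oxygen of ring B and the two-carbon unit is cut.
- Enabling feature: around ring A, C3(Br)–C4(Br)–C5(H)–C6(Br) is the four-carbon diene of 2,3,5-tribromothiophene with every substituent in place. The neighbouring C1(OH)/C2(OAr) pair is an alkyne that already carries the 2-bromophenoxy group, so no aryl C–O coupling is needed.
- Forward: ring B is bought as 2-bromophenol and O-alkylated at sp3 carbon. The side chain is converted into a silyl-capped aryloxyalkyne. Ring A is closed last by cycloaddition to the thiophene 1,1-dioxide with loss of SO2, then Si is exchanged for B and B for OH.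
- Stereochemistry: the target has no stereocentre. The only elements on the way are the Z double bond of a bromovinyl ether (set by bromination/elimination, erased in the alkyne) and a racemic bridged adduct that is never isolated.

Key step: step 6

Remark: 2,3,5-tribromothiophene, 2-bromophenol, 1,2-dibromoethane and chlorotrimethylsilane are taken as commercial.

**Route**

Step 1
Reactants: 1 2,3,5-tribromothiophene
Product: 2 2,3,5-tribromothiophene 1,1-dioxide
Conditions: (CF3CO)2O, urea·H2O2, CH2Cl2, 0 °C → rt (CF3CO3H formed in the flask)
Reagents that add atoms: trifluoroperacetic acid, OOC(=O)C(F)(F)F (both sulfone oxygens; generated from urea–hydrogen peroxide, NC(N)=O.OO)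
Why: Stepwise electrophilic oxygen transfer from the peracid to sulfur (thiophene to S-oxide to S,S-dioxide) is the standard route to halogenated thiophene 1,1-dioxides, trifluoroperacetic acid being strong enough for the electron-poor ring, and the bromines on both α-carbons should make the dioxide stable enough to isolate.

Step 2
Reactants: 3 2-bromophenol; 4 1,2-dibromoethane
Product: 5 1-bromo-2-(2-bromoethoxy)benzene
Conditions: K2CO3, 4 in excess, MeCN, reflux
Reagents that add atoms: none
Why: Williamson ether synthesis in which the phenoxide displaces one bromide of the primary dihalide by SN2 at sp3 carbon, the aryl bromide being inert and the excess of dihalide suppressing the bis-ether.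

Step 3
Reactants: 5 1-bromo-2-(2-bromoethoxy)benzene
Product: 6 1-bromo-2-(ethenyloxy)benzene (2-bromophenyl vinyl ether)
Conditions: KOt-Bu, DMSO, rt
Reagents that add atoms: none
Why: E2 dehydrobromination of a 2-aryloxyethyl bromide by a hindered alkoxide, the usual preparation of aryl vinyl ethers, in which the hydrogens next to oxygen are acidified and the bulk of the base disfavours substitution.

Step 4
Reactants: 6 1-bromo-2-(ethenyloxy)benzene
Product: 8 (Z)-1-bromo-2-[(2-bromoethenyl)oxy]benzene, via 1-bromo-2-(1,2-dibromoethoxy)benzene 7 (not isolated)
Conditions: Br2 (1 equiv), CH2Cl2, −78 °C; then PhNEt2, −78 → 90 °C (CH2Cl2 distilled off)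
Reagents that add atoms: bromine, BrBr
Why: Electrophilic addition of bromine to the electron-rich enol ether double bond is much faster at low temperature than substitution on the deactivated ring B, and the α-bromo ether 7 then loses HBr through its oxocarbenium ion under the amine (dehydrobromination as in the standard preparation of (Z)-1-bromo-2-ethoxyethene), which should favour the Z isomer that has H and Br anti for the following elimination.

Step 5
Reactants: 8 (Z)-1-bromo-2-[(2-bromoethenyl)oxy]benzene; 9 chlorotrimethylsilane
Product: 12 [(2-bromophenoxy)ethynyl]trimethylsilane, via 1-bromo-2-(ethynyloxy)benzene 10 (not isolated), via [(2-bromophenoxy)ethynyl]lithium 11 (not isolated)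
Conditions: LiN(i-Pr)2 (2.3 equiv), THF, −78 °C; then 9, −78 → 0 °C; aq. NaHCO3 work-up
Reagents that add atoms: none
Why: Anti E2 elimination of HBr from the Z-bromovinyl ether gives the terminal ynol ether 10, the second equivalent of amide converts it into the acetylide 11 and this is silylated on carbon by 9 (acetylide silylation), a lithium amide being used instead of an alkyllithium so that no bromine–lithium exchange can touch the aryl C–Br bond.

Step 6
Reactants: 2 2,3,5-tribromothiophene 1,1-dioxide; 12 [(2-bromophenoxy)ethynyl]trimethylsilane
Product: 14 [3,4,6-tribromo-2-(2-bromophenoxy)phenyl]trimethylsilane, via bridged sulfone cycloadduct 13 (not isolated)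
Conditions: PhMe, 80 °C, slow N2 purge (12 in slight excess)
Reagents that add atoms: none
Why: The diene of 2, whose LUMO is lowered by the sulfone and three bromines, and the oxygen-donor alkyne 12 should combine in a concerted but asynchronous inverse-electron-demand Diels–Alder reaction across the two α-carbons of 2, and the bridged adduct 13 then expels SO2 in a thermally allowed cheletropic step driven by aromatization. The closest known reaction type is the addition of alkynes to tetrahalothiophene 1,1-dioxides, which delivers polyhalobenzenes with extrusion of SO2. Ring A is closed by intermolecular [4+2] cycloaddition, the silicon-bearing alkyne carbon bonding to thiophene C5 (target C1–C6) and the oxygen-bearing alkyne carbon to thiophene C2 (target C2–C3), and the six-membered carbocycle remains when the sulfur bridge departs. No stereocentre is created in the product, since the two bridgehead centres of racemic 13 vanish on aromatization. The selectivity needed is regioselectivity between the diene termini: the silicon-bearing carbon is the nucleophilic end of 12 (β to oxygen, the positive charge building up on the oxygen-bearing carbon being stabilized by the oxygen lone pair and the β-silyl effect) and should lead bond formation, and its bulk should direct it to C5, whose neighbour C4 carries only hydrogen, so that the less hindered oxygen-bearing carbon ends up at C2 next to the C3 bromine. The 3,5,6-tribromo regioisomer is the by-product to expect and to remove by chromatography, while 12 cannot lose a ketene by a retro-ene path because its oxygen substituent is an aryl group without a β C–H, and the trimethylsilyl group should keep the alkyne from polymerizing.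

Step 7
Reactants: 14 [3,4,6-tribromo-2-(2-bromophenoxy)phenyl]trimethylsilane
Product: 16 [3,4,6-tribromo-2-(2-bromophenoxy)phenyl]boronic acid, via aryldibromoborane 15 (not isolated)
Conditions: BBr3, CH2Cl2, 0 °C → rt; volatiles removed; then H2O, THF, 0 °C
Reagents that add atoms: boron tribromide, BrB(Br)Br; water, O
Why: Electrophilic ipso-borodesilylation in which BBr3 attacks the silicon-bearing carbon, which is ortho to the donating aryloxy oxygen and gives a β-silyl-stabilized arenium ion that loses Me3SiBr, the diaryl ether having no alkyl C–O bond for BBr3 to cleave, after which water hydrolyses the B–Br bonds of 15.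

Step 8
Reactants: 16 [3,4,6-tribromo-2-(2-bromophenoxy)phenyl]boronic acid
Product: 17 3,4,6-tribromo-2-(2-bromophenoxy)phenol (target)
Conditions: 30% aq. H2O2, THF, aq. NaH2PO4/Na2HPO4 buffer (pH 7), 0 °C → rt
Reagents that add atoms: hydrogen peroxide, OO
Why: Peroxide oxidation of an arylboronic acid, in which hydroperoxide adds to boron, the aryl group migrates from boron to oxygen at the same ring carbon and the borate ester hydrolyses to the phenol, the near-neutral buffer being chosen so that oxidation outruns protodeboronation of the hindered, electron-poor boronic acid.

**Compound list**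

1 | 2,3,5-tribromothiophene | Brc1cc(Br)c(Br)s1 | starting material
2 | 2,3,5-tribromothiophene 1,1-dioxide | O=S1(=O)C(Br)=CC(Br)=C1Br | intermediate
3 | 2-bromophenol | Oc1ccccc1Br | starting material
4 | 1,2-dibromoethane | BrCCBr | starting material
5 | 1-bromo-2-(2-bromoethoxy)benzene | BrCCOc1ccccc1Br | intermediate
6 | 1-bromo-2-(ethenyloxy)benzene | C=COc1ccccc1Br | intermediate
7 | 1-bromo-2-(1,2-dibromoethoxy)benzene (racemic, not isolated) | BrCC(Br)Oc1ccccc1Br | intermediate
8 | (Z)-1-bromo-2-[(2-bromoethenyl)oxy]benzene | Br/C=C\Oc1ccccc1Br | intermediate
9 | chlorotrimethylsilane | C[Si](C)(C)Cl | starting material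
10 | 1-bromo-2-(ethynyloxy)benzene (not isolated) | C#COc1ccccc1Br | intermediate
11 | [(2-bromophenoxy)ethynyl]lithium (not isolated) | [Li]C#COc1ccccc1Br | intermediate
12 | [(2-bromophenoxy)ethynyl]trimethylsilane | C[Si](C)(C)C#COc1ccccc1Br | intermediate
13 | 1,2,4-tribromo-6-(2-bromophenoxy)-5-(trimethylsilyl)-7-thiabicyclo[2.2.1]hepta-2,5-diene 7,7-dioxide (racemic, bridgeheads fixed relative to each other by the bicycle, not isolated) | O=S1(=O)C2(Br)C(Br)=CC1(Br)C([Si](C)(C)C)=C2Oc1ccccc1Br | intermediate
14 | [3,4,6-tribromo-2-(2-bromophenoxy)phenyl]trimethylsilane | C[Si](C)(C)c1c(Br)cc(Br)c(Br)c1Oc1ccccc1Br | intermediate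
15 | dibromo[3,4,6-tribromo-2-(2-bromophenoxy)phenyl]borane (not isolated) | BrB(Br)c1c(Br)cc(Br)c(Br)c1Oc1ccccc1Br | intermediate
16 | [3,4,6-tribromo-2-(2-bromophenoxy)phenyl]boronic acid | OB(O)c1c(Br)cc(Br)c(Br)c1Oc1ccccc1Br | intermediate
17 | 3,4,6-tribromo-2-(2-bromophenoxy)phenol | Oc1c(Br)cc(Br)c(Br)c1Oc1ccccc1Br | target

**Count and risks**

Total step count: 8.
Longest linear sequence: 7 steps (from 2-bromophenol 3 through steps 2 to 8 to 17).

Steps most likely to fail:

Step 6. The two diene termini of 2 differ only in their neighbour (hydrogen or bromine), so the alkyne may add in both orientations and leave a mixture of regioisomeric arenes that is hard to separate. Slow cycloaddition could also let the dioxide dimerize. The fallback removes the regiochemical question by using a symmetrical diene and placing the C4 bromine last. It sets out from 12 and returns at 17.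
- Commercial 2,5-dibromothiophene is oxidized as in step 1 to 2,5-dibromothiophene 1,1-dioxide F1.
- Heating F1 with 12 in toluene should give, through the bridged 7-thianorbornadiene 7,7-dioxide adduct F2, [3,6-dibromo-2-(2-bromophenoxy)phenyl]trimethylsilane F3, the only regioisomer possible.
- BBr3 converts F3 through the aryldibromoborane F4 and aqueous hydrolysis into [3,6-dibromo-2-(2-bromophenoxy)phenyl]boronic acid F5.
- Buffered H2O2 oxidizes F5 to 3,6-dibromo-2-(2-bromophenoxy)phenol F6.
- Electrophilic bromination of F6 (Br2, AcOH, rt) should go para to the free hydroxyl group, the only open position it activates, and give 17.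

Step 7. Electrophilic attack of BBr3 at the silicon-bearing carbon may stall, because three bromines deactivate ring A and the silyl group sits between Br and OAr. The aryl–BBr2 group, once formed, may also cyclize onto ring B in an intramolecular bora-Friedel–Crafts reaction. The fallback carries a silicon group that can be oxidized directly, so that no electrophilic ipso-substitution is needed. It sets out from 8 and returns at 17.
- Elimination of 8 with LiN(i-Pr)2 as in step 5 (through 10 and 11) and quenching with chlorodimethylsilane give [(2-bromophenoxy)ethynyl]dimethylsilane F7.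
- Cycloaddition of F7 with 2 as in step 6 should give, through the bridged sulfone adduct F8, [3,4,6-tribromo-2-(2-bromophenoxy)phenyl]dimethylsilane F9.
- Tamao–Fleming oxidation of F9 (H2O2, KHCO3, THF/MeOH) converts Si–H into Si–O, lets the aryl group migrate from silicon to oxygen, and should give 17.

Step 5. The amide base may deprotonate ring B next to its bromine, leading to aryne formation. The lithium aryloxyacetylide may also decompose before it is silylated. The fallback separates elimination from metalation and avoids lithium altogether. It sets out from 8 and returns at 12.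
- KOt-Bu in THF at −40 → 0 °C, a base too weak to metalate the aryl ring, eliminates HBr from 8 to give the terminal alkyne 10, which is kept in solution and used at once.
- EtMgBr (THF, 0 °C), which does not exchange with aryl bromides, converts 10 into the magnesium acetylide, and silylation with 9 gives 12.

**Further compounds**

F1 | step 6 | 2,5-dibromothiophene 1,1-dioxide | O=S1(=O)C(Br)=CC=C1Br
F2 | step 6 | 1,4-dibromo-5-(2-bromophenoxy)-6-(trimethylsilyl)-7-thiabicyclo[2.2.1]hepta-2,5-diene 7,7-dioxide (racemic) | O=S1(=O)C2(Br)C=CC1(Br)C([Si](C)(C)C)=C2Oc1ccccc1Br
F3 | step 6 | [3,6-dibromo-2-(2-bromophenoxy)phenyl]trimethylsilane | C[Si](C)(C)c1c(Br)ccc(Br)c1Oc1ccccc1Br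
F4 | step 6 | dibromo[3,6-dibromo-2-(2-bromophenoxy)phenyl]borane | BrB(Br)c1c(Br)ccc(Br)c1Oc1ccccc1Br
F5 | step 6 | [3,6-dibromo-2-(2-bromophenoxy)phenyl]boronic acid | OB(O)c1c(Br)ccc(Br)c1Oc1ccccc1Br
F6 | step 6 | 3,6-dibromo-2-(2-bromophenoxy)phenol | Oc1c(Br)ccc(Br)c1Oc1ccccc1Br
F7 | step 7 | [(2-bromophenoxy)ethynyl]dimethylsilane | C[SiH](C)C#COc1ccccc1Br
F8 | step 7 | 1,2,4-tribromo-6-(2-bromophenoxy)-5-(dimethylsilyl)-7-thiabicyclo[2.2.1]hepta-2,5-diene 7,7-dioxide (racemic) | O=S1(=O)C2(Br)C(Br)=CC1(Br)C([SiH](C)C)=C2Oc1ccccc1Br
F9 | step 7 | [3,4,6-tribromo-2-(2-bromophenoxy)phenyl]dimethylsilane | C[SiH](C)c1c(Br)cc(Br)c(Br)c1Oc1ccccc1Br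
F0 | step 5 | none | none
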